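**Retrosynthetic overview**

1. Target **20** is eudesm-7(11)-en-8-one with a 3β-angelate and a 4α-acetate (eudesmane numbering: ring A = C1–C5, C10; ring B = C5–C10; C15 = carbon on C4). Removed first: both esters, then C7=C11 (acetone aldol on C8, done when C8 is the only ketone), then the C3 hydroxyl (directed reduction) and the C4 hydroxyl (hydrogen-atom-transfer oxygenation of a 4(15)-en-3-one). This leads back to the trans-decalin-3,8-dione **10**.
2. Feature used: the quaternary C10 (angular methyl) is β to the C8 carbonyl of ring B, so a C10 radical is the ring-opened form of a 1-siloxy-5-methylbicyclo[3.1.0]hexane (cleave C8–C10). C1 of ring A is the β-carbon of a C3 enone, so the same radical can form C1–C10.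
3. Key disconnection: **10** ⇒ dienone **9**; ring B arises by ring enlargement and ring A by 6-endo radical closure in one operation.
4. **9** ⇐ Weinreb amide (α-methylenation, vinyl Grignard) ⇐ Simmons–Smith cyclopropanation ⇐ catalytic asymmetric Mukaiyama–Michael addition of an acetate silyl ketene acetal to 2-methylcyclopent-2-en-1-one. This sets C5, from which C10, C4 and C3 follow.
5. Ring order: cyclopentene (bought) → cyclopropane (step 2) → rings B and A together (step 7).

Key step: step 7

Remarks on the chemistry (assumptions):
- Eudesmane numbering is used for all intermediates.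
- C15 is carried through the ring-forming step as a 4(15)-methylene instead of a 4-methyl group, and the silyl group is TBS. The precursor then has no C4 stereocentre to disturb the chair-like closure. The C4 oxygen can later be introduced regiospecifically, whereas a 4-methyl-3-oxo-trans-decalin enolises mainly toward C2 and the C8 ketone would compete.
- Silyl ketene acetal **2** is taken as a commercial reagent.

**Route**

Step 1
Reactants: 1 2-methylcyclopent-2-en-1-one; 2 1-(tert-butyldimethylsilyloxy)-1-methoxyethene
Product: 3 methyl 2-[(1S)-3-(tert-butyldimethylsilyloxy)-2-methylcyclopent-2-en-1-yl]acetate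
Conditions: chiral imidodiphosphorimidate (IDPi) Brønsted acid precatalyst (2 mol %, the enantiomer that leads to (S)-3), toluene, −60 °C
Reagents that add atoms: none
Why: Catalytic asymmetric Mukaiyama–Michael addition under chiral silylium ion-pair catalysis (the acid is silylated in situ by 2): the confined chiral anion leaves one face of the O-silylated enone open so that the acetate carbon adds to the β-carbon and sets C5 (S), and silyl transfer to the enolate oxygen delivers the tetrasubstituted C8=C10 silyl enol ether directly, which fixes which carbon later becomes the quaternary C10.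

Step 2
Reactants: 3 methyl 2-[(1S)-3-(tert-butyldimethylsilyloxy)-2-methylcyclopent-2-en-1-yl]acetate
Product: 4 methyl 2-[1-(tert-butyldimethylsilyloxy)-5-methylbicyclo[3.1.0]hexan-4-yl]acetate (cyclopropane anti to the side chain)
Conditions: Et2Zn, CH2I2, CH2Cl2, 0 °C → rt; pyridine, then aq. NaHCO3
Reagents that add atoms: diiodomethane, ICI
Why: Simmons–Smith cyclopropanation (diethylzinc variant) of the electron-rich silyl enol ether in the presence of the ester; the carbenoid should approach anti to the C5 side chain, but either cyclopropane diastereomer serves because C8 and C10 lose their configuration in step 7.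

Step 3
Reactants: 4 methyl 2-[1-(tert-butyldimethylsilyloxy)-5-methylbicyclo[3.1.0]hexan-4-yl]acetate
Product: 5 N-methoxy-N-methyl-2-[1-(tert-butyldimethylsilyloxy)-5-methylbicyclo[3.1.0]hexan-4-yl]acetamide
Conditions: MeNHOMe·HCl, iPrMgCl, THF, −20 → 0 °C
Reagents that add atoms: N,O-dimethylhydroxylamine hydrochloride, CNOC.Cl
Why: Weinreb amide formation from the methyl ester with the chloromagnesium amide of N,O-dimethylhydroxylamine, a mild aminolysis that leaves the siloxycyclopropane untouched and affects no stereocentre.

Step 4
Reactants: 5 N-methoxy-N-methyl-2-[1-(tert-butyldimethylsilyloxy)-5-methylbicyclo[3.1.0]hexan-4-yl]acetamide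
Product: 6 3-(dimethylamino)-N-methoxy-N-methyl-2-[1-(tert-butyldimethylsilyloxy)-5-methylbicyclo[3.1.0]hexan-4-yl]propanamide (C4 epimers)
Conditions: LDA, THF, −78 °C; Me2N+=CH2 I−, −78 → 0 °C
Reagents that add atoms: Eschenmoser's salt (N,N-dimethylmethyleneiminium iodide), C=[N+](C)C.[I-]
Why: Mannich reaction of the amide lithium enolate (C4 is the only acidic position) with Eschenmoser's salt introduces C15; the new C4 centre forms as a mixture and is erased in step 5.

Step 5
Reactants: 6 3-(dimethylamino)-N-methoxy-N-methyl-2-[1-(tert-butyldimethylsilyloxy)-5-methylbicyclo[3.1.0]hexan-4-yl]propanamide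
Product: 8 N-methoxy-N-methyl-2-[1-(tert-butyldimethylsilyloxy)-5-methylbicyclo[3.1.0]hexan-4-yl]prop-2-enamide, via trimethylammonium iodide 7 (not isolated)
Conditions: MeI, CH2Cl2, rt; then DBU, rt → 40 °C
Reagents that add atoms: none
Why: N-methylation to the quaternary ammonium salt followed by base-induced Hofmann-type β-elimination of trimethylamine gives the α-methylene amide (C4=C15) regiospecifically, since the only β-hydrogen is the acidic one on C4.

Step 6
Reactants: 8 N-methoxy-N-methyl-2-[1-(tert-butyldimethylsilyloxy)-5-methylbicyclo[3.1.0]hexan-4-yl]prop-2-enamide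
Product: 9 2-[1-(tert-butyldimethylsilyloxy)-5-methylbicyclo[3.1.0]hexan-4-yl]penta-1,4-dien-3-one
Conditions: CH2=CHMgBr, THF, −78 → −20 °C; inverse quench into cold 1 M aq. NaHSO4/Et2O; BHT; used at once without concentrating to dryness
Reagents that add atoms: vinylmagnesium bromide, C=C[Mg]Br
Why: Weinreb ketone synthesis: the magnesium-chelated tetrahedral intermediate stops at mono-addition of the vinyl Grignard reagent and collapses on the cold acidic inverse quench, which also keeps the released hydroxylamine protonated so that it does not add to the cross-conjugated dienone; C5 is untouched.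

Step 7
Reactants: 9 2-[1-(tert-butyldimethylsilyloxy)-5-methylbicyclo[3.1.0]hexan-4-yl]penta-1,4-dien-3-one
Product: 10 (5α,10β)-10-methyl-4-methylidenedecalin-3,8-dione (trans-fused; eudesmane numbering)
Conditions: 9-mesityl-3,6-di-tert-butyl-10-phenylacridinium tetrafluoroborate (5 mol %), MeCN/H2O 9:1, 5 mM, 450 nm LEDs, 20 °C, argon
Reagents that add atoms: none
Why: The photoexcited acridinium (E*red about +2 V) oxidises the siloxycyclopropane to its radical cation, whose strain-releasing β-scission breaks the internal C8–C10 bond (tertiary radical rather than the primary radical from C8–C9 cleavage) and, after loss of the silyl group to water, leaves the six-membered ring-B ketone, so ring B is closed by ring enlargement of the cyclopentane. The nucleophilic tertiary C10 radical then adds to the unsubstituted terminus C1 of the vinyl ketone in a 6-endo-trig closure of ring A (C1–C10), since 5-exo attack at the α-carbon C2 is polarity-mismatched and would give a primary radical, and the 4-methylene carbon cannot be reached (four-membered ring). The resulting α-keto radical at C2 is reduced by the acridinyl radical and protonated, which turns the catalyst over without a stoichiometric oxidant or reductant. The closest known reactions are the photoinduced-electron-transfer, iron(III) and manganese(III) ring expansion–cyclisations of bicyclic siloxycyclopropanes bearing alkenyl chains and the Giese additions of cyclopropanol-derived β-keto radicals to enones. The new stereocentre C10 is controlled by C5: in the chair-like transition state the chain on C5 is equatorial on ring B and C1 bonds to the radical face that leaves the methyl axial, which should give the trans-fused decalin as in stepwise radical polyene cyclisations of 1-methylcyclohexyl radicals. The step needs regioselective scission (secured by the C10 methyl), 6-endo selectivity (secured by the enone polarity) and trans selectivity (secured only by C5, the main risk), and high dilution suppresses intermolecular addition to the dienone.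

Step 8
Reactants: 10 (5α,10β)-10-methyl-4-methylidenedecalin-3,8-dione
Product: 12 4α-hydroxy-4β,10β-dimethyl-5α-decalin-3,8-dione, via 4α-hydroperoxide 11 (not isolated)
Conditions: Mn(dpm)3 (10 mol %), PhSiH3, O2 (1 atm), iPrOH/CH2Cl2, 0 °C; then P(OEt)3
Reagents that add atoms: dioxygen, O=O
Why: Mukaiyama-type hydration of an enone (manganese hydride hydrogen-atom transfer to C15, oxygen capture by the tertiary α-keto radical at C4, phosphite reduction of the hydroperoxide) places the oxygen regiospecifically on C4 without any enolisation, leaves the saturated C8 ketone alone, and should deliver oxygen on the α-face because the β-face of C4 is screened by the 1,3-diaxial C10 methyl, giving 4α-OH/4β-CH3.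

Step 9
Reactants: 12 4α-hydroxy-4β,10β-dimethyl-5α-decalin-3,8-dione
Product: 13 3β,4α-dihydroxy-4β,10β-dimethyl-5α-decalin-8-one
Conditions: Me4NBH(OAc)3, MeCN/AcOH, −20 → 0 °C
Reagents that add atoms: none
Why: Hydroxyl-directed reduction with triacetoxyborohydride (Saksena–Evans reduction): only the ketone next to the free 4α-OH is reduced, hydride being delivered to the α-face (axial attack, also favoured sterically by the axial 4β-methyl) to give the equatorial 3β-OH trans to O-4, while the C8 ketone, which has no directing hydroxyl, is not touched.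

Step 10
Reactants: 13 3β,4α-dihydroxy-4β,10β-dimethyl-5α-decalin-8-one
Product: 14 3β,4α-bis(triethylsilyloxy)-4β,10β-dimethyl-5α-decalin-8-one
Conditions: TESOTf, 2,6-lutidine, CH2Cl2, −78 → 0 °C
Reagents that add atoms: triethylsilyl trifluoromethanesulfonate, CC[Si](CC)(CC)OS(=O)(=O)C(F)(F)F
Why: Silylation of the secondary and the tertiary hydroxyl with the silyl triflate/2,6-lutidine system protects the diol for the enolate chemistry at C8 and changes no stereocentre.

Step 11
Reactants: 14 3β,4α-bis(triethylsilyloxy)-4β,10β-dimethyl-5α-decalin-8-one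
Product: 15 7-(2-hydroxypropan-2-yl)-3β,4α-bis(triethylsilyloxy)-4β,10β-dimethyl-5α-decalin-8-one (C7 epimers)
Conditions: LDA, THF, −78 °C; acetone, −78 °C; AcOH quench at −78 °C
Reagents that add atoms: acetone, CC(C)=O
Why: Directed (kinetic) aldol addition: LDA removes the unhindered axial 7α-H of what is now the only ketone (C9 is neopentyl beside the quaternary C10) and the lithium enolate adds to acetone; the C7 centre formed here is erased in step 12.

Step 12
Reactants: 15 7-(2-hydroxypropan-2-yl)-3β,4α-bis(triethylsilyloxy)-4β,10β-dimethyl-5α-decalin-8-one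
Product: 17 3β,4α-bis(triethylsilyloxy)eudesm-7(11)-en-8-one, via tertiary mesylate 16 (not isolated)
Conditions: MsCl, Et3N, DMAP (cat.), CH2Cl2, 0 °C; then DBU, rt
Reagents that add atoms: none
Why: Aldol dehydration by mesylation of the tertiary alcohol (through sulfene) and E1cB elimination through the C8 enolate gives the conjugated tetrasubstituted C7=C11 isopropylidene ketone, and any isopropenyl isomer is equilibrated to the conjugated enone by DBU.

Step 13
Reactants: 17 3β,4α-bis(triethylsilyloxy)eudesm-7(11)-en-8-one
Product: 18 3β,4α-dihydroxyeudesm-7(11)-en-8-one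
Conditions: HF·pyridine, pyridine/THF, 0 °C → rt
Reagents that add atoms: none
Why: Fluoride-mediated cleavage of both triethylsilyl ethers under mildly acidic conditions that disturb neither the enone nor the tertiary carbinol; no stereocentre changes.

Step 14
Reactants: 18 3β,4α-dihydroxyeudesm-7(11)-en-8-one
Product: 19 3β-angeloyloxy-4α-hydroxyeudesm-7(11)-en-8-one
Conditions: angelic acid, 2,4,6-trichlorobenzoyl chloride, Et3N, toluene, rt; then 18, toluene, 80 °C (no DMAP)
Reagents that add atoms: angelic acid [(Z)-2-methylbut-2-enoic acid], C/C=C(/C)C(=O)O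
Why: Yamaguchi-type mixed-anhydride esterification acylates the secondary equatorial 3β-OH selectively over the hindered tertiary 4α-OH and is a DMAP-free angeloylation that avoids Z→E isomerisation to the tiglate; the configuration at C3 is retained.

Step 15
Reactants: 19 3β-angeloyloxy-4α-hydroxyeudesm-7(11)-en-8-one
Product: 20 3β-angeloyloxy-4α-acetoxyeudesm-7(11)-en-8-one (CNP0141494.1)
Conditions: Ac2O, Sc(OTf)3 (5 mol %), MeCN, −20 → 0 °C
Reagents that add atoms: acetic anhydride, CC(=O)OC(C)=O
Why: Lewis-acid-catalysed acetylation (scandium triflate/acetic anhydride) of the hindered tertiary 4α-OH at low temperature, where ionisation at C4 is disfavoured by the adjacent acyloxy group, completes the target without touching the angelate.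

**Compound list**

1 | 2-methylcyclopent-2-en-1-one | CC1=CCCC1=O | starting material
2 | 1-(tert-butyldimethylsilyloxy)-1-methoxyethene | COC(=C)O[Si](C)(C)C(C)(C)C | starting material
3 | methyl 2-[(1S)-3-(tert-butyldimethylsilyloxy)-2-methylcyclopent-2-en-1-yl]acetate | COC(=O)C[C@@H]1CCC(O[Si](C)(C)C(C)(C)C)=C1C | intermediate
4 | methyl 2-[1-(tert-butyldimethylsilyloxy)-5-methylbicyclo[3.1.0]hexan-4-yl]acetate (cyclopropane anti to the side chain) | COC(=O)C[C@@H]1CC[C@@]2(O[Si](C)(C)C(C)(C)C)C[C@@]12C | intermediate
5 | N-methoxy-N-methyl-2-[1-(tert-butyldimethylsilyloxy)-5-methylbicyclo[3.1.0]hexan-4-yl]acetamide | CON(C)C(=O)C[C@@H]1CC[C@@]2(O[Si](C)(C)C(C)(C)C)C[C@@]12C | intermediate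
6 | 3-(dimethylamino)-N-methoxy-N-methyl-2-[1-(tert-butyldimethylsilyloxy)-5-methylbicyclo[3.1.0]hexan-4-yl]propanamide (C4 epimers) | CON(C)C(=O)C(CN(C)C)[C@@H]1CC[C@@]2(O[Si](C)(C)C(C)(C)C)C[C@@]12C | intermediate
7 | trimethylammonium iodide of 6 (C4 epimers) | CON(C)C(=O)C(C[N+](C)(C)C)[C@@H]1CC[C@@]2(O[Si](C)(C)C(C)(C)C)C[C@@]12C.[I-] | intermediate
8 | N-methoxy-N-methyl-2-[1-(tert-butyldimethylsilyloxy)-5-methylbicyclo[3.1.0]hexan-4-yl]prop-2-enamide | CON(C)C(=O)C(=C)[C@@H]1CC[C@@]2(O[Si](C)(C)C(C)(C)C)C[C@@]12C | intermediate
9 | 2-[1-(tert-butyldimethylsilyloxy)-5-methylbicyclo[3.1.0]hexan-4-yl]penta-1,4-dien-3-one (key-step precursor) | C=CC(=O)C(=C)[C@@H]1CC[C@@]2(O[Si](C)(C)C(C)(C)C)C[C@@]12C | intermediate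
10 | (5α,10β)-10-methyl-4-methylidenedecalin-3,8-dione (trans-fused; key-step product) | C=C1C(=O)CC[C@]2(C)CC(=O)CC[C@@H]12 | intermediate
11 | 4α-hydroperoxy-4β,10β-dimethyl-5α-decalin-3,8-dione | O=C1CC[C@]2(C)CC(=O)CC[C@H]2[C@]1(C)OO | intermediate
12 | 4α-hydroxy-4β,10β-dimethyl-5α-decalin-3,8-dione | O=C1CC[C@]2(C)CC(=O)CC[C@H]2[C@]1(C)O | intermediate
13 | 3β,4α-dihydroxy-4β,10β-dimethyl-5α-decalin-8-one | O[C@H]1CC[C@]2(C)CC(=O)CC[C@H]2[C@]1(C)O | intermediate
14 | 3β,4α-bis(triethylsilyloxy)-4β,10β-dimethyl-5α-decalin-8-one | CC[Si](CC)(CC)O[C@H]1CC[C@]2(C)CC(=O)CC[C@H]2[C@]1(C)O[Si](CC)(CC)CC | intermediate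
15 | 7-(2-hydroxypropan-2-yl)-3β,4α-bis(triethylsilyloxy)-4β,10β-dimethyl-5α-decalin-8-one (C7 epimers) | CC[Si](CC)(CC)O[C@H]1CC[C@]2(C)CC(=O)C(C(C)(C)O)C[C@H]2[C@]1(C)O[Si](CC)(CC)CC | intermediate
16 | methanesulfonate of 15 at the tertiary hydroxyl (C7 epimers) | CC[Si](CC)(CC)O[C@H]1CC[C@]2(C)CC(=O)C(C(C)(C)OS(C)(=O)=O)C[C@H]2[C@]1(C)O[Si](CC)(CC)CC | intermediate
17 | 3β,4α-bis(triethylsilyloxy)eudesm-7(11)-en-8-one | CC[Si](CC)(CC)O[C@H]1CC[C@]2(C)CC(=O)C(=C(C)C)C[C@H]2[C@]1(C)O[Si](CC)(CC)CC | intermediate
18 | 3β,4α-dihydroxyeudesm-7(11)-en-8-one | O[C@H]1CC[C@]2(C)CC(=O)C(=C(C)C)C[C@H]2[C@]1(C)O | intermediate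
19 | 3β-angeloyloxy-4α-hydroxyeudesm-7(11)-en-8-one | C/C=C(/C)C(=O)O[C@H]1CC[C@]2(C)CC(=O)C(=C(C)C)C[C@H]2[C@]1(C)O | intermediate
20 | 3β-angeloyloxy-4α-acetoxyeudesm-7(11)-en-8-one (CNP0141494.1) | C/C=C(/C)C(=O)O[C@H]1CC[C@]2(C)CC(=O)C(=C(C)C)C[C@H]2[C@]1(C)OC(C)=O | target

**Step count and risks**

Total step count: 15. Longest linear sequence: 15 steps (1 → 20).

Steps most likely to fail:

1. Step 7. The tertiary C10 radical may be quenched or add intermolecularly to a dienone before ring closure, the catalyst may fail to turn over at the α-keto radical, or closure may occur partly on the wrong face of C10 (cis-fusion). Fallback for the radical-partition and turnover problems (it does not correct cis-fusion): the radical is generated by an inner-sphere stoichiometric oxidation instead of photoinduced electron transfer. Setting out from 9, the silyl ether is cleaved (HF·pyridine, THF, 0 °C) to the free cyclopropanol 2-(1-hydroxy-5-methylbicyclo[3.1.0]hexan-4-yl)penta-1,4-dien-3-one F1. This is treated with manganese(III) tris(picolinate) in DMF at 0 °C in the presence of tributyltin hydride as terminal hydrogen donor, a known way of generating β-keto radicals from cyclopropanols and adding them to electron-poor alkenes. The sequence returns to the route at 10.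

2. Step 1. Facial discrimination on the α-methyl enone may be insufficient, giving low enantiomeric purity at C5. Fallback by classical resolution: setting out from 1 and 2, step 1 is run with an achiral silyl triflimide catalyst and the racemate is carried through steps 2–9. Racemic 13 is esterified at O-3 with (S)-O-methylmandelic acid (DCC, DMAP), giving the (S)-2-methoxy-2-phenylacetate of 13 F2 and the diastereomeric ester derived from the antipode of 13 F3. The two are separated by chromatography or crystallisation, and F2 is methanolysed (K2CO3, MeOH). The sequence returns to the route at enantiopure 13.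

3. Step 6. The liberated hydroxylamine may add to the cross-conjugated dienone, or the dienone may polymerise during isolation. Fallback by an oxidation-state detour that forms the dienone in the absence of any amine: setting out from 8, DIBAL-H (THF, −78 °C) gives the aldehyde 2-[1-(tert-butyldimethylsilyloxy)-5-methylbicyclo[3.1.0]hexan-4-yl]prop-2-enal F4. Vinylmagnesium bromide adds to give the divinyl carbinol 2-[1-(tert-butyldimethylsilyloxy)-5-methylbicyclo[3.1.0]hexan-4-yl]penta-1,4-dien-3-ol F5. Oxidation with MnO2 or Dess–Martin periodinane returns to the route at 9, which is taken directly into step 7.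

Further compounds
F1 | step 7 | 2-(1-hydroxy-5-methylbicyclo[3.1.0]hexan-4-yl)penta-1,4-dien-3-one | C=CC(=O)C(=C)[C@@H]1CC[C@@]2(O)C[C@@]12C
F2 | step 1 | 3-O-[(S)-2-methoxy-2-phenylacetyl] ester of 13 | CO[C@@H](c1ccccc1)C(=O)O[C@H]1CC[C@]2(C)CC(=O)CC[C@H]2[C@]1(C)O
F3 | step 1 | 3-O-[(S)-2-methoxy-2-phenylacetyl] ester of the antipode of 13 | CO[C@@H](c1ccccc1)C(=O)O[C@@H]1CC[C@@]2(C)CC(=O)CC[C@@H]2[C@@]1(C)O
F4 | step 6 | 2-[1-(tert-butyldimethylsilyloxy)-5-methylbicyclo[3.1.0]hexan-4-yl]prop-2-enal | C=C(C=O)[C@@H]1CC[C@@]2(O[Si](C)(C)C(C)(C)C)C[C@@]12C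
F5 | step 6 | 2-[1-(tert-butyldimethylsilyloxy)-5-methylbicyclo[3.1.0]hexan-4-yl]penta-1,4-dien-3-ol | C=CC(O)C(=C)[C@@H]1CC[C@@]2(O[Si](C)(C)C(C)(C)C)C[C@@]12C
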